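Start from a small charge: the maple run, with a quarter of the alder run's catalyst per litre at the same loading.

| flask | substrate | catalyst | remark | time |
|---|---|---|---|---|
| oak | 0.19 M | 6.4 mol% | run made earlier |  |
| maple | 0.095 M | 6.4 mol% | run made earlier |  |
| alder | 0.38 M | 6.4 mol% | run made earlier |  |
| elm | 0.19 M | 9.6 mol% | run made earlier |  |
| Saturday's | 0.19 M (fed, over 8.00 h) | 6.4 mol% | all but substrate at the start; substrate goes in evenly over 8.00 h, the run ends at 10 h | 10 h |
| Sunday's | 0.19 M | 6.4 mol% | everything together in a closed stirred flask, run for 10 h | 10 h |
| Wednesday's | 0.19 M | 6.4 mol% | a single well-mixed tank run continuously and read at steady state, 10 h in it on average |  |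

| run | time / h | target / % | substrate / % |
|---|---|---|---|
| oak | 2.50 | 26 | 36 |
| oak | 5.00 | 45 | 13 |
| oak | 8.00 | 50 | 11 |
| oak | 10.0 | 48 | 9 |
| maple | 1.00 | 7 | 61 |
| maple | 2.00 | 14 | 42 |
| maple | 5.00 | 36 | 15 |
| maple | 12.0 | 48 | 6 |
| alder | 1.00 | 11 | 64 |
| alder | 2.00 | 25 | 42 |
| alder | 5.00 | 46 | 15 |
| alder | 12.0 | 45 | 8 |
| elm | 1.00 | 8 | 67 |
| elm | 2.00 | 19 | 44 |
| elm | 5.00 | 47 | 14 |
| elm | 12.0 | 48 | 5 |

(scatter of a reading: 2 percentage points)

- the stated concentrations are those of everything mixed, before any reaction; amounts are the same in each set-up
- the earlier runs were read with a standard deviation of 2 percentage points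
- the feed brings no volume worth counting
- the earlier runs were made in a closed, stirred flask

* the set-up with the highest amount of target at the outlet or at the end, in percent of the substrate put in ("none" if the first two lie within 2 percentage points) (Saturday's / Sunday's / Wednesday's / none)
* amount of target at the outlet or at the end, in percent of the substrate put in, Saturday's
* amount of target at the outlet or at the end, in percent of the substrate put in, Sunday's
* amount of target at the outlet or at the end, in percent of the substrate put in, Wednesday's

Read two times. Substrate stands at 42% after 2.00 h in both maple and alder, so let T, its mean time of first fall, be 2.31 h. Target at that time climbs with catalyst per litre: 14% in maple, 19% in elm, 25% in alder. Maple reaches alder's figure at about 3.50 h, trailing by 1.50 h. Take the wait between substrate lost and target formed as inverse to catalyst per litre. The trail is then maple's wait less alder's, which is a quarter of it, so maple's wait is 2.00 h. With twice that catalyst per litre, Saturday's flask waits 1.00 h: call this the hand-over time θ.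

θ is shorter than T, but T is only 2.31 times θ, so I count these two times as of like size and call neither step rate-limiting. Saturday's last substrate has 2.00 h, less than T plus θ, so I put Saturday's below Sunday's.

The forecast agrees: 42% for Saturday's, since “late-fed substrate is unfinished at 10 h”, 49% for Sunday's, 38% for Wednesday's, and Sunday's as best.

The flasks give 42.5%, 49.4% and 32.8%, with Sunday's best, so the forecast parts on Wednesday's by 5.2 percentage points.

    substrate → intermediate (k = 8.08 × 10⁻⁵ s⁻¹)
    catalyst + intermediate → catalyst + target (k = 0.0151 M⁻¹ s⁻¹)
    substrate ⇌ dormant form (K = 0.853, k = 4.43 × 10⁻⁵ s⁻¹)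
    target → over-reaction product (k = 2.01 × 10⁻⁵ s⁻¹)

At 5.88 h in Saturday's flask, substrate's half-life by its step to intermediate is 2.4 h, longer than the 1.0 h of intermediate by the catalyst step. Saturday's time after the feed is twice θ, and it ends with 10.5% intermediate beside 42.5% target. At 0.11 M of substrate and the same loading, θ becomes 1.73 h, and that neighbour flask ends with 18.5% intermediate and 36.8% target.

The data come from a simulation for substances that don't exist; noise was put on by code.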